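Per minute, Sub in the amber and teal runs loses a share of what stands that hardly shifts with the charge. Taking k = ln(charged/left)/t at the last reading gives 0.664 min⁻¹ for amber and 0.644 min⁻¹ for teal.

| setting | amber | teal | flask |
|---|---|---|---|
| Sub | 0.085 M | 0.13 M | 0.17 M |
| Spx | 24 mM (held) | 24 mM (held) | 24 mM (held) |
| remark | run made earlier | run made earlier |  |
| time |  |  | 2.0 min |

| run | time / min | Sub.Spx2 / % | Sid / % | Sub / % |
|---|---|---|---|---|
| amber | 0.200 | 3 | 2 | 89 |
| amber | 0.667 | 18 | 6 | 67 |
| amber | 1.00 | 21 | 13 | 55 |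
| amber | 1.50 | 23 | 21 | 39 |
| amber | 2.50 | 20 | 45 | 19 |
| teal | 0.500 | 12 | 5 | 71 |
| teal | 1.00 | 20 | 11 | 52 |
| teal | 1.33 | 21 | 16 | 41 |
| teal | 2.00 | 19 | 30 | 27 |
| teal | 2.50 | 15 | 35 | 20 |

(scatter of a reading: 2 percentage points)

- at the start none of Spx is in solution

- how much Sub.Spx2 the flask holds at 2.0 min, in percent of the Sub charged
- how much Sid the flask holds at 2.0 min, in percent of the Sub charged
- concentration of Spx2 at 2.0 min, in M

The mean of the two is

ka = 0.654 min⁻¹

the apparent pseudo-first-order constant of Sub with Spx held at 24 mM, so that in this reckoning Sub left at time t is exp(−ka·t) of the charge.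

Spx2 starts from nothing, yet amber reads 89 % Sub at 0.200 min against 87.7 % from the rule, so this reckoning draws the flask's curve at slope ka from the start. By the rule, ln(2)/ka = 1.06 min takes half of the flask's charge, and at the asked time

Sub = exp(−ka·t) = 27.0 %

with the rule's curve running on toward zero.

Teal, the higher charge, shows the product curves. Sub.Spx2 reads 21 % at 1.33 min, and at 2.00 min Sid reads 30 %, above the 19 % of Sub.Spx2, so this reckoning puts Sid ahead in the flask. Teal's balance then falls short by 24.0 %. Scaled by charge on the assumption that the shortfall follows it: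

shortfall = 31.4 %
Sub.Spx2 + Sid = 41.6 %

Spx2 is read in neither run, and this reckoning gives it no figure. The forecast gives 16 % Sub.Spx2, 26 % Sid and 0.02 M Spx2, the last “very uncertain because nothing measures it directly”.

The flask gives 17.8 % Sub.Spx2, 22.6 % Sid and 0.0157 M Spx2, and 34.2 % of the charge stands in Tgt, each Tgt counted as the two Sub it holds.

    Sub + Spx2 → Sub.Spx2 (k = 0.500 M⁻¹ s⁻¹)
    Spx2 + Sub.Spx2 → Sid (k = 0.920 M⁻¹ s⁻¹)
    2 Sub → Tgt (k = 0.0260 M⁻¹ s⁻¹)
    Spx ⇌ Spx2, rate k4*(csat - [Spx2]) (kL = 0.0980 s⁻¹)

Sub in the flask stands at 25.3 % against the reckoned 27.0 %, and the formula that gave ka comes to 0.686 min⁻¹ for this flask. The neighbour charged with 0.10 M holds 27.5 % Sub at 2.00 min, and the same formula comes to 0.645 min⁻¹ there.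

The numbers in the tables are simulated with made-up constants; scatter was added.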